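**Retrosynthetic overview**
- Target ⇐ desilylation and exhaustive acetylation of a labd-14-ene tetraol carrying silyl ethers on O3 and O13.
- The C12–C13 bond and both side-chain stereocentres ⇐ chiral-phosphoric-acid-catalysed γ-silyloxy-γ-methylallylboration of a sclareolide-type lactol.
- Lactol ⇐ 6-oxo-8α,12-olide; the C6 oxygen comes from the Δ5 alkene, and the lactone from a ketene-ylide butenolide annulation on an 8α-hydroxy-8-methyl-9-ketone.
- Decalin ⇐ Wieland–Miescher-type enedione with an angular CH2OPiv group, by deconjugative gem-dimethylation and axial-selective C3 reduction.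
- Enedione ⇐ prolinamide-catalysed desymmetrising aldol condensation of an achiral triketone. Ring order: ring B (from cyclohexane-1,3-dione) first, ring A in the organocatalytic step, then a temporary γ-lactone that is reopened to the side chain.

Assumption: the SMILES is read literally as (3R,5R,6R,8R,9R,10R,12R,13S), i.e. 3α-OH, 5α-H, 6β-OAc, 8α-OAc, 9α-H, 10β-CH2OAc; labdane numbering is used for all bicyclic compounds (C17 = CH3 on C8, C20 = CH2O on C10, β = face of C20).

**Step 1**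
Reactants: 1 cyclohexane-1,3-dione; 2 but-3-en-2-one
Product: 4 2-(hydroxymethyl)-2-(3-oxobutyl)cyclohexane-1,3-dione, via Michael adduct 3 (not isolated)
Conditions: H2O, Et3N (5 mol%), rt; then 37% aq. CH2O, rt
Reagents that add atoms: formaldehyde, C=O
Why: Michael addition of the acidic 1,3-dione to the enone, then aldol hydroxymethylation at the remaining doubly activated C–H; no stereocentre is formed.

**Step 2**
Reactants: 4 2-(hydroxymethyl)-2-(3-oxobutyl)cyclohexane-1,3-dione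
Product: 5 [2,6-dioxo-1-(3-oxobutyl)cyclohexyl]methyl pivalate
Conditions: PivCl, pyridine, DMAP (cat.), CH2Cl2, 0 °C
Reagents that add atoms: pivaloyl chloride, CC(C)(C)C(=O)Cl
Why: Acylation of the primary alcohol blocks retro-aldol loss of formaldehyde and hemiketal formation, and the pivalate has no α-hydrogen for the later base steps.

**Step 3**
Reactants: 5 [2,6-dioxo-1-(3-oxobutyl)cyclohexyl]methyl pivalate
Product: 7 [(8aS)-1,6-dioxo-1,2,3,4,6,7,8,8a-octahydronaphthalen-8a-yl]methyl pivalate (3,9-dioxo-Δ4 enedione with 10β-CH2OPiv), via cis-fused aldol ketol 6 (not isolated)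
Conditions: N-tosyl-(Sa)-binam-L-prolinamide (5 mol%), PhCO2H (2.5 mol%), neat, rt
Reagents that add atoms: none
Why: Hajos–Parrish–Eder–Sauer–Wiechert desymmetrising intramolecular aldol condensation, in which the enamine of the L-prolinamide attacks one enantiotopic ring carbonyl through a hydrogen-bonded transition state (same sense as L-proline, which gives the (S)-Wieland–Miescher ketone), setting C10 as the first stereocentre.

**Step 4**
Reactants: 7 Wieland–Miescher-type enedione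
Product: 8 C9 1,3-dioxolane of 7 (3-oxo-Δ4 enone kept)
Conditions: HOCH2CH2OH, p-TsOH·H2O (cat.), 4 Å MS, rt
Reagents that add atoms: ethane-1,2-diol, OCCO
Why: Acid-catalysed ketalisation is faster at the saturated C9 ketone than at the conjugated enone, as established for the Wieland–Miescher ketone.

**Step 5**
Reactants: 8 C9 dioxolane enone
Product: 9 4,4-dimethyl-Δ5-3-ketone 9-dioxolane (10β-CH2OPiv)
Conditions: KOt-Bu (3 equiv), THF, 0 °C; MeI (6 equiv), 0 °C→rt
Reagents that add atoms: iodomethane, CI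
Why: Deconjugative α,α-dialkylation through the extended dienolate (γ-deprotonation at C6) puts both methyl groups on C4 and leaves the Δ5 alkene, while the ketal prevents methylation at C8.

**Step 6**
Reactants: 9 4,4-dimethyl-Δ5-3-ketone 9-dioxolane
Product: 11 3α-(tert-butyldimethylsilyloxy)-4,4-dimethyl-Δ5 9-dioxolane (10β-CH2OPiv), via 3α-alcohol 10 (not isolated)
Conditions: Li(s-Bu)3BH, THF, −78 °C; then TBSOTf, 2,6-lutidine, −78→0 °C
Reagents that add atoms: tert-butyldimethylsilyl trifluoromethanesulfonate, CC(C)(C)[Si](C)(C)OS(=O)(=O)C(F)(F)F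
Why: The bulky borohydride attacks the gem-dimethyl-flanked C3 ketone equatorially to give the axial 3α-alkoxide (3R), which is trapped in situ as its silyl ether.

**Step 7**
Reactants: 11 3α-silyloxy 9-dioxolane
Product: 12 3α-(tert-butyldimethylsilyloxy)-4,4-dimethyl-Δ5-9-ketone (10β-CH2OPiv)
Conditions: PPTS, THF/H2O (4:1), 60 °C
Reagents that add atoms: water, O
Why: Mild acid hydrolysis of the dioxolane; the hindered secondary TBS ether and the pivalate survive.

**Step 8**
Reactants: 12 3α-silyloxy-Δ5-9-ketone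
Product: 13 8-methyl derivative of 12 (mixture of C8 epimers)
Conditions: LiN(i-Pr)2, THF, −78 °C; MeI, −78→−20 °C
Reagents that add atoms: iodomethane, CI
Why: Kinetic enolate alkylation; the only ketone can enolise only towards C8 (C10 is quaternary), and the C8 configuration is erased in the next step.

**Step 9**
Reactants: 13 8-methyl-9-ketone
Product: 14 8α-hydroxy-8β-methyl-9-ketone (3α-OTBS, Δ5, 10β-CH2OPiv)
Conditions: KN(SiMe3)2, THF, −78 °C; 2-(phenylsulfonyl)-3-phenyloxaziridine; aq. NH4Cl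
Reagents that add atoms: 2-(phenylsulfonyl)-3-phenyloxaziridine, O=S(=O)(c1ccccc1)N1OC1c1ccccc1
Why: Davis enolate hydroxylation; the oxaziridine approaches the tetrasubstituted enolate from the α-face, anti to the axial C20 group on the adjacent C10, giving 8α-OH and axial 8β-CH3 (8R).

**Step 10**
Reactants: 14 8α-hydroxy-8β-methyl-9-ketone
Product: 15 Δ9(11)-8α,12-butenolide (3α-OTBS, Δ5, 10β-CH2OPiv)
Conditions: Ph3P=C=C=O, toluene, 110 °C
Reagents that add atoms: (triphenylphosphoranylidene)ketene, O=C=C=P(c1ccccc1)(c1ccccc1)c1ccccc1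
Why: Bestmann ylide annulation; the tertiary O–H adds across the ketene C=C to an ester-stabilised ylide, which closes by intramolecular Wittig olefination of the hindered C9 ketone and brings in C11 and C12.

**Step 11**
Reactants: 15 Δ9(11)-butenolide
Product: 16 8α,12-olide with 9α-H (3α-OTBS, Δ5, 10β-CH2OPiv)
Conditions: H2 (4 atm), 5% Rh/Al2O3, EtOAc, rt
Reagents that add atoms: none
Why: Heterogeneous hydrogenation adds to the butenolide C9=C11 from the α-face (the β-face is shielded by 8β-CH3 and C20), setting 9α-H (9R) in a trans-fused sclareolide-type lactone, while the neopentylic Δ5 alkene is inert.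

**Step 12**
Reactants: 16 Δ5-8α,12-olide
Product: 18 6-oxo-8α,12-olide with 5α-H (3α-OTBS, 10β-CH2OPiv), via 6α-alkylborane 17 (not isolated)
Conditions: BH3·SMe2, THF, 0 °C→rt; then NMO, (n-Pr4N)(RuO4) (5 mol%), 4 Å MS, CH2Cl2, rt
Reagents that add atoms: borane dimethyl sulfide complex, C[S+](C)[BH3-] (boron of 17 only); 4-methylmorpholine N-oxide, C[N+]1([O-])CCOCC1 (ketone oxygen of 18)
Why: Hydroboration adds B–H syn from the α-face (B to C6, H to C5, giving the trans-decalin, 5R), and the C–B bond is oxidised through to the ketone in a one-pot hydroboration–oxidation.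

**Step 13**
Reactants: 18 6-oxo-8α,12-olide
Product: 19 8α,12-lactol 6β,20-diol (3α-OTBS; C12 anomers)
Conditions: i-Bu2AlH (6 equiv), CH2Cl2, −78 °C; aq. potassium sodium tartrate
Reagents that add atoms: none
Why: Hydride reduction at −78 °C stops at the lactol, reduces the C6 ketone from the open α-face (the β-face is blocked by 4β-CH3 and C20) to the axial 6β-alcohol (6R), and cleaves the pivalate.

**Step 14**
Reactants: 2 but-3-en-2-one
Product: 20 tert-butyl(buta-1,3-dien-2-yloxy)dimethylsilane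
Conditions: TBSOTf, Et3N, Et2O, 0 °C
Reagents that add atoms: tert-butyldimethylsilyl trifluoromethanesulfonate, CC(C)(C)[Si](C)(C)OS(=O)(=O)C(F)(F)F
Why: Soft enolisation and O-silylation of the enone gives the 2-silyloxydiene.

**Step 15**
Reactants: 20 tert-butyl(buta-1,3-dien-2-yloxy)dimethylsilane
Product: 21 (E)-2-[3-(tert-butyldimethylsilyloxy)but-2-en-1-yl]-4,4,5,5-tetramethyl-1,3,2-dioxaborolane (CH3 cis to CH2B)
Conditions: HBpin, Ni(cod)2 (2.5 mol%), PCy3 (2.5 mol%), toluene, rt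
Reagents that add atoms: pinacolborane, [H]B1OC(C)(C)C(C)(C)O1
Why: Nickel-catalysed 1,4-hydroboration of the s-cis-bound diene (H to C1, B to the unsubstituted terminus) places CH3 and CH2B cis on the new double bond.

**Step 16**
Reactants: 19 8α,12-lactol 6β,20-diol; 21 (E)-γ-silyloxy-γ-methylallylboronate
Product: 23 (12R,13S)-3α,13-bis(tert-butyldimethylsilyloxy)labd-14-ene-6β,8α,12,20-tetraol, via 12-O-pinacolboronate 22 (not isolated)
Conditions: (S)-TRIP phosphoric acid (10 mol%), 21 (2.5 equiv), 4 Å MS, toluene, −30→0 °C; then aq. NaHCO3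
Reagents that add atoms: none
Why: Proposed new method: a chiral-phosphoric-acid-catalysed allylboration in which the lactol opens to its hydroxy aldehyde and reacts through a closed chair transition state (acid hydrogen-bonded to a boronate oxygen, formyl H to P=O) with C11 equatorial, γ-OTBS equatorial (E position) and γ-CH3 axial, giving the 12,13-anti relationship; the (S)-catalyst is chosen for Si-face attack (12R, hence 13S) by analogy with the known benzaldehyde case, so the C12–C13 bond, both stereocentres and the tertiary silyl ether form in one step; the closest known reactions are phosphoric-acid-catalysed allyl- and crotylboration of aldehydes with pinacol allylboronates and (E)-γ-alkoxyallylboration to anti-1,2-diols, and what is new is the γ,γ-disubstituted enol-silane boronate and the lactol as aldehyde surrogate.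

**Step 17**
Reactants: 23 bis-silyl tetraol
Product: 24 (12R,13S)-3α,13-bis(tert-butyldimethylsilyloxy)labd-14-ene-6β,8α,12,20-tetrayl tetraacetate
Conditions: Ac2O, Et3N, DMAP (1 equiv), CH2Cl2, 40 °C
Reagents that add atoms: acetic anhydride, CC(=O)OC(C)=O
Why: DMAP-catalysed acylation, forced to include the tertiary 8α-OH and the hindered axial 6β-OH, while the two silyl ethers keep O3 and O13 free of acetate.

**Step 18**
Reactants: 24 bis-silyl tetraacetate
Product: 25 (3R,5R,6R,8R,9R,10R,12R,13S)-3,13-dihydroxylabd-14-ene-6,8,12,20-tetrayl tetraacetate (target)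
Conditions: HF·pyridine, pyridine/THF, 0→40 °C
Reagents that add atoms: none
Why: Fluoride-mediated cleavage of both TBS ethers; the acetates and the tertiary allylic alcohol are stable to buffered HF.

**Compound list**
1 | cyclohexane-1,3-dione | O=C1CCCC(=O)C1 | starting material
2 | but-3-en-2-one | CC(=O)C=C | starting material
3 | 2-(3-oxobutyl)cyclohexane-1,3-dione | CC(=O)CCC1C(=O)CCCC1=O | intermediate (not isolated)
4 | 2-(hydroxymethyl)-2-(3-oxobutyl)cyclohexane-1,3-dione | CC(=O)CCC1(CO)C(=O)CCCC1=O | intermediate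
5 | [2,6-dioxo-1-(3-oxobutyl)cyclohexyl]methyl pivalate | CC(=O)CCC1(COC(=O)C(C)(C)C)C(=O)CCCC1=O | intermediate
6 | cis-fused aldol ketol (5β-OH, 3,9-dioxo, 10β-CH2OPiv) | O=C1CC[C@]2(COC(=O)C(C)(C)C)C(=O)CCC[C@]2(O)C1 | intermediate (not isolated)
7 | [(8aS)-1,6-dioxo-1,2,3,4,6,7,8,8a-octahydronaphthalen-8a-yl]methyl pivalate | O=C1C=C2CCCC(=O)[C@@]2(COC(=O)C(C)(C)C)CC1 | intermediate
8 | C9 1,3-dioxolane of 7 | O=C1C=C2CCCC3(OCCO3)[C@@]2(COC(=O)C(C)(C)C)CC1 | intermediate
9 | 4,4-dimethyl-Δ5-3-ketone 9-dioxolane | O=C1C(C)(C)C2=CCCC3(OCCO3)[C@@]2(COC(=O)C(C)(C)C)CC1 | intermediate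
10 | 3α-alcohol of 9 | O[C@H]1C(C)(C)C2=CCCC3(OCCO3)[C@@]2(COC(=O)C(C)(C)C)CC1 | intermediate (not isolated)
11 | 3α-TBS ether 9-dioxolane | CC(C)(C)[Si](C)(C)O[C@H]1C(C)(C)C2=CCCC3(OCCO3)[C@@]2(COC(=O)C(C)(C)C)CC1 | intermediate
12 | 3α-OTBS-4,4-dimethyl-Δ5-9-ketone | CC(C)(C)[Si](C)(C)O[C@H]1C(C)(C)C2=CCCC(=O)[C@@]2(COC(=O)C(C)(C)C)CC1 | intermediate
13 | 8-methyl-9-ketone (C8 epimers) | CC(C)(C)[Si](C)(C)O[C@H]1C(C)(C)C2=CCC(C)C(=O)[C@@]2(COC(=O)C(C)(C)C)CC1 | intermediate
14 | 8α-hydroxy-8β-methyl-9-ketone | CC(C)(C)[Si](C)(C)O[C@H]1C(C)(C)C2=CC[C@@](C)(O)C(=O)[C@@]2(COC(=O)C(C)(C)C)CC1 | intermediate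
15 | Δ9(11)-8α,12-butenolide | CC(C)(C)[Si](C)(C)O[C@H]1C(C)(C)C2=CC[C@@]3(C)OC(=O)C=C3[C@@]2(COC(=O)C(C)(C)C)CC1 | intermediate
16 | Δ5-8α,12-olide (9α-H) | CC(C)(C)[Si](C)(C)O[C@H]1C(C)(C)C2=CC[C@@]3(C)OC(=O)C[C@@H]3[C@@]2(COC(=O)C(C)(C)C)CC1 | intermediate
17 | 6α-alkylborane (5α-H) | CC(C)(C)[Si](C)(C)O[C@H]1C(C)(C)[C@@H]2[C@@H](B)C[C@@]3(C)OC(=O)C[C@@H]3[C@@]2(COC(=O)C(C)(C)C)CC1 | intermediate (not isolated)
18 | 6-oxo-8α,12-olide (5α-H) | CC(C)(C)[Si](C)(C)O[C@H]1C(C)(C)[C@@H]2C(=O)C[C@@]3(C)OC(=O)C[C@@H]3[C@@]2(COC(=O)C(C)(C)C)CC1 | intermediate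
19 | 8α,12-lactol 6β,20-diol (3α-OTBS) | CC(C)(C)[Si](C)(C)O[C@H]1C(C)(C)[C@@H]2[C@H](O)C[C@@]3(C)OC(O)C[C@@H]3[C@@]2(CO)CC1 | intermediate
20 | tert-butyl(buta-1,3-dien-2-yloxy)dimethylsilane | C=CC(=C)O[Si](C)(C)C(C)(C)C | intermediate
21 | (E)-2-[3-(tert-butyldimethylsilyloxy)but-2-en-1-yl]-4,4,5,5-tetramethyl-1,3,2-dioxaborolane | C/C(O[Si](C)(C)C(C)(C)C)=C\CB1OC(C)(C)C(C)(C)O1 | intermediate
22 | 12-O-pinacolboronate of 23 | C=C[C@](C)(O[Si](C)(C)C(C)(C)C)[C@@H](C[C@@H]1[C@@]2(CO)CC[C@@H](O[Si](C)(C)C(C)(C)C)C(C)(C)[C@@H]2[C@H](O)C[C@@]1(C)O)OB1OC(C)(C)C(C)(C)O1 | intermediate (not isolated)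
23 | (12R,13S)-3α,13-bis(TBSO)labd-14-ene-6β,8α,12,20-tetraol | C=C[C@](C)(O[Si](C)(C)C(C)(C)C)[C@@H](C[C@@H]1[C@@]2(CO)CC[C@@H](O[Si](C)(C)C(C)(C)C)C(C)(C)[C@@H]2[C@H](O)C[C@@]1(C)O)O | intermediate
24 | tetraacetate of 23 | C=C[C@](C)(O[Si](C)(C)C(C)(C)C)[C@@H](C[C@@H]1[C@@]2(COC(C)=O)CC[C@@H](O[Si](C)(C)C(C)(C)C)C(C)(C)[C@@H]2[C@H](OC(C)=O)C[C@@]1(C)OC(C)=O)OC(C)=O | intermediate
25 | (3R,5R,6R,8R,9R,10R,12R,13S)-3,13-dihydroxylabd-14-ene-6,8,12,20-tetrayl tetraacetate | C=C[C@](C)(O)[C@@H](C[C@@H]1[C@@]2(COC(C)=O)CC[C@@H](O)C(C)(C)[C@@H]2[C@H](OC(C)=O)C[C@@]1(C)OC(C)=O)OC(C)=O | target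

**Step count and risks**
Total steps: 18. Longest linear sequence: 16 (steps 1–13 and 16–18); steps 14–15 are a two-step branch to reagent 21.

The three steps most likely to fail:

1. Step 16 (proposed new allylboration). Risks are protodesilylation of the enol silane by the acid, slow lactol opening, and the facial sense on this substrate. The fallback uses known chemistry, sets out from 19 and comes back at 25. (E)-But-2-en-2-yllithium (from (E)-2-bromobut-2-ene and t-BuLi) adds to 19 to give the 13(E)-ene allylic alcohol tetraol F1 (C12 epimers separated, 12R kept). Hydroxyl-directed epoxidation (VO(acac)2, t-BuOOH, erythro-selective for 2-substituted allylic alcohols) gives the 13,14-epoxy alcohol F2, whose epoxide oxygen becomes O13. Acetylation under step 17 conditions gives the epoxy tetraacetate F3, the epoxide masking the tertiary alcohol. PhSeNa (PhSeSePh, NaBH4, EtOH) opens the epoxide at the less hindered C14 to the hydroxy selenide F4. H2O2 gives the selenoxide F5, which syn-eliminates towards C15 to the 13-hydroxy tetraacetate 3α-TBS ether F6. HF·pyridine as in step 18 then gives 25.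

2. Step 10 (ylide annulation on a ketone flanked by two quaternary carbons). The fallback sets out from 14 and comes back at 15. Acetylation of the tertiary alcohol (Ac2O, DMAP, Et3N) gives the 8α-acetoxy ketone F7. LiN(SiMe3)2 in THF at −78 °C effects an intramolecular acetate aldol to the cis-fused 9β-hydroxy-8α,12-olide F8. Dehydration (SOCl2, pyridine) can only go towards C11 and gives 15.

3. Step 12 (hydroboration of a hindered alkene beside a lactone). The fallback sets out from 16 and comes back at 18. m-CPBA epoxidises from the α-face to the 5α,6α-epoxide F9. BF3·OEt2 promotes Meinwald rearrangement with a 6→5 hydride shift to the cis-fused 5β-H 6-ketone F10. DBU then epimerises C5 to the trans-fused 18.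

**Further compounds**
F1 | step 16 | (12R,13E)-3α-(TBSO)labd-13-ene-6β,8α,12,20-tetraol | C/C=C(\C)[C@H](O)C[C@@H]1[C@@]2(CO)CC[C@@H](O[Si](C)(C)C(C)(C)C)C(C)(C)[C@@H]2[C@H](O)C[C@@]1(C)O
F2 | step 16 | erythro 13,14-epoxide of F1 | C[C@H]4O[C@]4(C)[C@H](O)C[C@@H]1[C@@]2(CO)CC[C@@H](O[Si](C)(C)C(C)(C)C)C(C)(C)[C@@H]2[C@H](O)C[C@@]1(C)O
F3 | step 16 | 6β,8α,12,20-tetraacetate of F2 | C[C@H]4O[C@]4(C)[C@H](OC(C)=O)C[C@@H]1[C@@]2(COC(C)=O)CC[C@@H](O[Si](C)(C)C(C)(C)C)C(C)(C)[C@@H]2[C@H](OC(C)=O)C[C@@]1(C)OC(C)=O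
F4 | step 16 | 14-phenylseleno-13-hydroxy tetraacetate | C[C@H]([Se]c1ccccc1)[C@](C)(O)[C@H](OC(C)=O)C[C@@H]1[C@@]2(COC(C)=O)CC[C@@H](O[Si](C)(C)C(C)(C)C)C(C)(C)[C@@H]2[C@H](OC(C)=O)C[C@@]1(C)OC(C)=O
F5 | step 16 | selenoxide of F4 | C[C@H]([Se](=O)c1ccccc1)[C@](C)(O)[C@H](OC(C)=O)C[C@@H]1[C@@]2(COC(C)=O)CC[C@@H](O[Si](C)(C)C(C)(C)C)C(C)(C)[C@@H]2[C@H](OC(C)=O)C[C@@]1(C)OC(C)=O
F6 | step 16 | 13-hydroxy tetraacetate 3α-TBS ether (24 without the 13-O-silyl group) | C=C[C@](C)(O)[C@@H](C[C@@H]1[C@@]2(COC(C)=O)CC[C@@H](O[Si](C)(C)C(C)(C)C)C(C)(C)[C@@H]2[C@H](OC(C)=O)C[C@@]1(C)OC(C)=O)OC(C)=O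
F7 | step 10 | 8α-acetate of 14 | CC(C)(C)[Si](C)(C)O[C@H]1C(C)(C)C2=CC[C@@](C)(OC(C)=O)C(=O)[C@@]2(COC(=O)C(C)(C)C)CC1
F8 | step 10 | cis-fused 9β-hydroxy-8α,12-olide | CC(C)(C)[Si](C)(C)O[C@H]1C(C)(C)C2=CC[C@@]3(C)OC(=O)C[C@@]3(O)[C@@]2(COC(=O)C(C)(C)C)CC1
F9 | step 12 | 5α,6α-epoxide of 16 | CC(C)(C)[Si](C)(C)O[C@H]1C(C)(C)[C@]23O[C@H]2C[C@@]4(C)OC(=O)C[C@@H]4[C@@]3(COC(=O)C(C)(C)C)CC1
F10 | step 12 | 5β-H 6-ketone (cis-decalin epimer of 18) | CC(C)(C)[Si](C)(C)O[C@H]1C(C)(C)[C@H]2C(=O)C[C@@]3(C)OC(=O)C[C@@H]3[C@@]2(COC(=O)C(C)(C)C)CC1
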